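## Retrosynthetic overview

1. The last carbon–carbon bond is the C(=O)–CH= bond of the enone: Nozaki–Hiyama–Kishi union of an (E)-vinyl iodide (oxanone half) with a β,γ-unsaturated aldehyde (aryl half), then allylic oxidation and phenol desilylation.
2. Aryl half: Pd-catalysed coupling of a benzylic chloride with the alkenylalane from carboalumination of but-3-yn-1-ol sets the E ArCH2–CH=C(Me) alkene; the arene is functionalised by ortho-lithiation of silylated 4-methoxy-3-methylphenol.
3. Oxanone half: the ring O–CMe2 bond comes from intramolecular oxymercuration of an isopropenyl carbinol, made by an Ipc2BCl aldol of a methyl ketone with methacrolein (sets ring C5).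
4. The methyl ketone comes from (S)-lactic acid by Seebach alkylation of its pivalaldehyde acetal with an iodoalkyl (E)-vinyl iodide from carboalumination of pent-4-yn-1-ol (sets ring C2).
5. Ring order: the benzene ring is bought; the oxanone is the only ring built, and it is closed before the fragment union.

Assumption: the (−)-Ipc2BCl enolate of the methyl ketone is taken to attack the Re face of methacrolein (the usual sense for methyl ketone enolates, giving the 3R carbinol); if the 3S epimer predominates, (+)-Ipc2BCl is used instead.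

## Route

Step 1
Reactants: 1 (S)-lactic acid, 2 pivalaldehyde (2,2-dimethylpropanal)
Product: 3 (2S,5S)-2-tert-butyl-5-methyl-1,3-dioxolan-4-one
Conditions: cat. TsOH·H2O, cat. H2SO4, pentane, reflux, Dean–Stark; recrystallise at −78 °C
Reagents that add atoms: none
Why: Acid-catalysed acetalisation with water removal gives mainly the cis dioxolanone, the lactate centre fixing the new acetal carbon (tert-butyl cis to methyl, 2S), and crystallisation removes the trans isomer.

Step 2
Reactants: 4 pent-4-yn-1-ol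
Product: 6 (4E)-5-iodo-4-methylpent-4-en-1-ol, via alkenylalane 5 (not isolated)
Conditions: Me3Al (3 equiv), Cp2ZrCl2 (0.25 equiv), CH2Cl2, 0 °C to rt; then I2, THF, −30 to 0 °C
Reagents that add atoms: trimethylaluminium C[Al](C)C; iodine II
Why: Negishi zirconium-catalysed carboalumination adds Me–Al syn and regioselectively across the terminal alkyne, and iodinolysis of the C–Al bond with retention fixes the E trisubstituted vinyl iodide.

Step 3
Reactants: 6 (4E)-5-iodo-4-methylpent-4-en-1-ol
Product: 7 (1E)-1,5-diiodo-2-methylpent-1-ene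
Conditions: PPh3, I2, imidazole, CH2Cl2, 0 °C to rt
Reagents that add atoms: iodine II
Why: Appel-type iodination converts the primary alcohol into the iodide by SN2 displacement of the oxyphosphonium group while the vinyl iodide is untouched.

Step 4
Reactants: 3 (2S,5S)-2-tert-butyl-5-methyl-1,3-dioxolan-4-one, 7 (1E)-1,5-diiodo-2-methylpent-1-ene
Product: 9 (2S,5R)-2-tert-butyl-5-[(4E)-5-iodo-4-methylpent-4-en-1-yl]-5-methyl-1,3-dioxolan-4-one, via lithium enolate 8 (not isolated)
Conditions: LiN(iPr)2 (1.05 equiv), THF, −78 °C; then 7, DMPU, −78 to −30 °C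
Reagents that add atoms: none
Why: Seebach self-regeneration of stereocentres: the planar enolate is alkylated by the primary iodide on the face anti to the tert-butyl group, so the chain replaces H with retention and the quaternary carbon (5R, the future ring C2) is set with high diastereoselectivity.

Step 5
Reactants: 9 (2S,5R)-2-tert-butyl-5-[(4E)-5-iodo-4-methylpent-4-en-1-yl]-5-methyl-1,3-dioxolan-4-one
Product: 10 (2R,6E)-2-hydroxy-7-iodo-N-methoxy-N,2,6-trimethylhept-6-enamide
Conditions: MeNH(OMe)·HCl, Me3Al, CH2Cl2, 0 °C to rt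
Reagents that add atoms: N,O-dimethylhydroxylamine hydrochloride CNOC.Cl
Why: Weinreb aminolysis by the aluminium amide opens the activated acylal-type lactone and the hemiacetal collapses on work-up with loss of pivalaldehyde, leaving the quaternary centre untouched.

Step 6
Reactants: 10 (2R,6E)-2-hydroxy-7-iodo-N-methoxy-N,2,6-trimethylhept-6-enamide
Product: 11 (3R,7E)-3-hydroxy-8-iodo-3,7-dimethyloct-7-en-2-one
Conditions: MeMgBr (3.5 equiv), THF, 0 °C
Reagents that add atoms: methylmagnesium bromide C[Mg]Br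
Why: Weinreb ketone synthesis: the chelated tetrahedral intermediate stops at mono-addition and releases the methyl ketone on work-up.

Step 7
Reactants: 11 (3R,7E)-3-hydroxy-8-iodo-3,7-dimethyloct-7-en-2-one
Product: 12 (3R,7E)-8-iodo-3,7-dimethyl-3-(trimethylsilyloxy)oct-7-en-2-one
Conditions: TMSCl, imidazole, DMF, rt
Reagents that add atoms: chlorotrimethylsilane C[Si](C)(C)Cl
Why: Silylation masks the tertiary hydroxyl so that the methyl group is the only site for boron enolisation.

Step 8
Reactants: 12 (3R,7E)-8-iodo-3,7-dimethyl-3-(trimethylsilyloxy)oct-7-en-2-one, 13 methacrolein (2-methylprop-2-enal)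
Product: 16 (3R,6R,10E)-3,6-dihydroxy-11-iodo-2,6,10-trimethylundeca-1,10-dien-5-one, via boron enolate 14 (not isolated), via silylated aldol adduct 15 (not isolated)
Conditions: (−)-Ipc2BCl, Et3N, Et2O, 0 °C; 13, −78 to −20 °C; H2O2, MeOH, pH 7 buffer, 0 °C; then citric acid, MeOH, rt
Reagents that add atoms: none
Why: Paterson boron aldol reaction: the bis(isopinocampheyl) enol borinate adds to methacrolein under reagent control (Re-face attack, 3R carbinol, about 5:1 expected since the quaternary centre exerts little bias), and mild acid then removes the TMS ether.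

Step 9
Reactants: 16 (3R,6R,10E)-3,6-dihydroxy-11-iodo-2,6,10-trimethylundeca-1,10-dien-5-one
Product: 18 (2R,5R)-5-hydroxy-2-[(4E)-5-iodo-4-methylpent-4-en-1-yl]-2,6,6-trimethyloxan-3-one, via alkylmercury chloride 17 (not isolated)
Conditions: Hg(OCOCF3)2, CH2Cl2, 0 °C; aq. NaCl; then NaBH4, aq. NaOH, THF, −20 °C, 5 min
Reagents that add atoms: none
Why: Intramolecular oxymercuration (Markovnikov 6-exo attack of the tertiary hydroxyl on the isopropenyl group) and fast borohydride demercuration close the oxanone ring without touching either stereocentre, the vinyl iodide being inert and the minor C5 epimer from step 8 being removed by chromatography here.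

Step 10
Reactants: 19 4-methoxy-3-methylphenol
Product: 20 (4-methoxy-3-methylphenoxy)tri(propan-2-yl)silane
Conditions: TIPSCl, imidazole, DMF, rt
Reagents that add atoms: chlorotri(propan-2-yl)silane CC(C)[Si](Cl)(C(C)C)C(C)C
Why: Imidazole-promoted silylation of the phenol installs a bulky, base-stable group that survives lithiation and is removed last.

Step 11
Reactants: 20 (4-methoxy-3-methylphenoxy)tri(propan-2-yl)silane
Product: 22 [2-methoxy-3-methyl-5-(triisopropylsilyloxy)phenyl]methanol, via aryllithium 21 (not isolated)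
Conditions: n-BuLi, TMEDA, Et2O, 0 °C to rt; then (CH2O)n, −78 °C to rt
Reagents that add atoms: formaldehyde (from paraformaldehyde) C=O
Why: Directed ortho-metalation: the methoxy group directs lithiation to its only free ortho position while the bulky silyloxy group does not direct, and formaldehyde hydroxymethylates the aryllithium.

Step 12
Reactants: 22 [2-methoxy-3-methyl-5-(triisopropylsilyloxy)phenyl]methanol
Product: 23 [3-(chloromethyl)-4-methoxy-5-methylphenoxy]tri(propan-2-yl)silane
Conditions: MsCl, Et3N, CH2Cl2, 0 °C to rt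
Reagents that add atoms: methanesulfonyl chloride CS(=O)(=O)Cl
Why: Mesylation of the electron-rich benzylic alcohol is followed in situ by SN2 displacement by chloride, giving the benzylic chloride needed for cross-coupling.

Step 13
Reactants: 23 [3-(chloromethyl)-4-methoxy-5-methylphenoxy]tri(propan-2-yl)silane, 24 but-3-yn-1-ol
Product: 26 (3E)-5-[2-methoxy-3-methyl-5-(triisopropylsilyloxy)phenyl]-3-methylpent-3-en-1-ol, via alkenylalane 25 (not isolated)
Conditions: 24, Me3Al (3 equiv), Cp2ZrCl2 (0.25 equiv), CH2Cl2, 0 °C to rt; excess Me3Al evaporated; then 23, Pd(PPh3)4 (5 mol %), THF, rt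
Reagents that add atoms: trimethylaluminium C[Al](C)C
Why: Negishi carboalumination followed by palladium-catalysed cross-coupling of the alkenylalane with the benzylic chloride forms the aryl–CH2–CH= bond with retention, fixing the E trisubstituted alkene.

Step 14
Reactants: 26 (3E)-5-[2-methoxy-3-methyl-5-(triisopropylsilyloxy)phenyl]-3-methylpent-3-en-1-ol
Product: 27 (3E)-5-[2-methoxy-3-methyl-5-(triisopropylsilyloxy)phenyl]-3-methylpent-3-enal
Conditions: Dess–Martin periodinane, NaHCO3, CH2Cl2, 0 °C; used at once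
Reagents that add atoms: none
Why: Dess–Martin oxidation under buffered, non-basic conditions gives the β,γ-unsaturated aldehyde without migration of the alkene into conjugation.

Step 15
Reactants: 18 (2R,5R)-5-hydroxy-2-[(4E)-5-iodo-4-methylpent-4-en-1-yl]-2,6,6-trimethyloxan-3-one, 27 (3E)-5-[2-methoxy-3-methyl-5-(triisopropylsilyloxy)phenyl]-3-methylpent-3-enal
Product: 28 (2R,5R)-5-hydroxy-2-{(4E,8E)-6-hydroxy-10-[2-methoxy-3-methyl-5-(triisopropylsilyloxy)phenyl]-4,8-dimethyldeca-4,8-dien-1-yl}-2,6,6-trimethyloxan-3-one (both epimers at the side-chain carbinol)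
Conditions: CrCl2 (6 equiv), NiCl2 (2 mol %), DMSO, rt
Reagents that add atoms: none
Why: Nozaki–Hiyama–Kishi coupling: the alkenylchromium species formed by nickel-catalysed activation of the vinyl iodide adds to the aldehyde but not to the hindered ring ketone, tolerates the free hydroxyl and keeps the E geometry, the new carbinol centre forming as a mixture that the next oxidation removes.

Step 16
Reactants: 28 (2R,5R)-5-hydroxy-2-{(4E,8E)-6-hydroxy-10-[2-methoxy-3-methyl-5-(triisopropylsilyloxy)phenyl]-4,8-dimethyldeca-4,8-dien-1-yl}-2,6,6-trimethyloxan-3-one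
Product: 29 (2R,5R)-5-hydroxy-2-{(4E,8E)-10-[2-methoxy-3-methyl-5-(triisopropylsilyloxy)phenyl]-4,8-dimethyl-6-oxodeca-4,8-dien-1-yl}-2,6,6-trimethyloxan-3-one
Conditions: activated MnO2 (20 equiv), CH2Cl2, rt
Reagents that add atoms: none
Why: Chemoselective allylic oxidation: activated MnO2 oxidises only the allylic alcohol to the E enone under neutral conditions that leave the saturated ring hydroxyl and the non-conjugated alkene in place.

Step 17
Reactants: 29 (2R,5R)-5-hydroxy-2-{(4E,8E)-10-[2-methoxy-3-methyl-5-(triisopropylsilyloxy)phenyl]-4,8-dimethyl-6-oxodeca-4,8-dien-1-yl}-2,6,6-trimethyloxan-3-one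
Product: 30 (2R,5R)-5-hydroxy-2-[(4E,8E)-10-(5-hydroxy-2-methoxy-3-methylphenyl)-4,8-dimethyl-6-oxodeca-4,8-dien-1-yl]-2,6,6-trimethyloxan-3-one (CNP0268050.2)
Conditions: Bu4NF, AcOH (1:1), THF, 0 °C
Reagents that add atoms: none
Why: Fluoride-mediated desilylation cleaves the aryl silyl ether quickly at 0 °C while the acetic acid buffer prevents base-induced alkene migration, retro-aldol cleavage or β-elimination of the β-hydroxy ketone.

## Compound list

1 | (S)-lactic acid | C[C@H](O)C(=O)O | starting material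
2 | pivalaldehyde | CC(C)(C)C=O | starting material
3 | (2S,5S)-2-tert-butyl-5-methyl-1,3-dioxolan-4-one | C[C@@H]1O[C@H](C(C)(C)C)OC1=O | intermediate
4 | pent-4-yn-1-ol | C#CCCCO | starting material
5 | dimethyl[(1E)-5-(dimethylalumanyloxy)-2-methylpent-1-en-1-yl]alumane | C[Al](C)/C=C(\C)CCCO[Al](C)C | intermediate (not isolated)
6 | (4E)-5-iodo-4-methylpent-4-en-1-ol | I/C=C(\C)CCCO | intermediate
7 | (1E)-1,5-diiodo-2-methylpent-1-ene | I/C=C(\C)CCCI | intermediate
8 | lithium (2S)-2-tert-butyl-5-methyl-1,3-dioxol-4-olate | CC1=C(O[Li])O[C@@H](C(C)(C)C)O1 | intermediate (not isolated)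
9 | (2S,5R)-2-tert-butyl-5-[(4E)-5-iodo-4-methylpent-4-en-1-yl]-5-methyl-1,3-dioxolan-4-one | C[C@]1(CCC/C(C)=C/I)O[C@H](C(C)(C)C)OC1=O | intermediate
10 | (2R,6E)-2-hydroxy-7-iodo-N-methoxy-N,2,6-trimethylhept-6-enamide | I/C=C(\C)CCC[C@@](C)(O)C(=O)N(C)OC | intermediate
11 | (3R,7E)-3-hydroxy-8-iodo-3,7-dimethyloct-7-en-2-one | I/C=C(\C)CCC[C@@](C)(O)C(C)=O | intermediate
12 | (3R,7E)-8-iodo-3,7-dimethyl-3-(trimethylsilyloxy)oct-7-en-2-one | I/C=C(\C)CCC[C@@](C)(O[Si](C)(C)C)C(C)=O | intermediate
13 | methacrolein | C=C(C)C=O | starting material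
14 | (3R,7E)-8-iodo-3,7-dimethyl-3-(trimethylsilyloxy)octa-1,7-dien-2-yl bis[(1R,2S,3R,5R)-2,6,6-trimethylbicyclo[3.1.1]heptan-3-yl]borinate | I/C=C(\C)CCC[C@@](C)(O[Si](C)(C)C)C(=C)OB([C@@H]1C[C@@H]2C[C@H]([C@H]1C)C2(C)C)[C@@H]3C[C@@H]4C[C@H]([C@H]3C)C4(C)C | intermediate (not isolated)
15 | (3R,6R,10E)-3-hydroxy-11-iodo-2,6,10-trimethyl-6-(trimethylsilyloxy)undeca-1,10-dien-5-one | I/C=C(\C)CCC[C@@](C)(O[Si](C)(C)C)C(=O)C[C@@H](O)C(C)=C | intermediate (not isolated)
16 | (3R,6R,10E)-3,6-dihydroxy-11-iodo-2,6,10-trimethylundeca-1,10-dien-5-one | I/C=C(\C)CCC[C@@](C)(O)C(=O)C[C@@H](O)C(C)=C | intermediate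
17 | chloro({(3R,6R)-3-hydroxy-6-[(4E)-5-iodo-4-methylpent-4-en-1-yl]-2,6-dimethyl-5-oxooxan-2-yl}methyl)mercury (both C2 epimers) | I/C=C(\C)CCC[C@@]1(C)OC(C)(C[Hg]Cl)[C@H](O)CC1=O | intermediate (not isolated)
18 | (2R,5R)-5-hydroxy-2-[(4E)-5-iodo-4-methylpent-4-en-1-yl]-2,6,6-trimethyloxan-3-one | I/C=C(\C)CCC[C@@]1(C)OC(C)(C)[C@H](O)CC1=O | intermediate
19 | 4-methoxy-3-methylphenol | COc1ccc(O)cc1C | starting material
20 | (4-methoxy-3-methylphenoxy)tri(propan-2-yl)silane | COc1ccc(O[Si](C(C)C)(C(C)C)C(C)C)cc1C | intermediate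
21 | [2-methoxy-3-methyl-5-(triisopropylsilyloxy)phenyl]lithium | [Li]c1cc(O[Si](C(C)C)(C(C)C)C(C)C)cc(C)c1OC | intermediate (not isolated)
22 | [2-methoxy-3-methyl-5-(triisopropylsilyloxy)phenyl]methanol | OCc1cc(O[Si](C(C)C)(C(C)C)C(C)C)cc(C)c1OC | intermediate
23 | [3-(chloromethyl)-4-methoxy-5-methylphenoxy]tri(propan-2-yl)silane | ClCc1cc(O[Si](C(C)C)(C(C)C)C(C)C)cc(C)c1OC | intermediate
24 | but-3-yn-1-ol | C#CCCO | starting material
25 | dimethyl[(1E)-4-(dimethylalumanyloxy)-2-methylbut-1-en-1-yl]alumane | C[Al](C)/C=C(\C)CCO[Al](C)C | intermediate (not isolated)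
26 | (3E)-5-[2-methoxy-3-methyl-5-(triisopropylsilyloxy)phenyl]-3-methylpent-3-en-1-ol | OCC/C(C)=C/Cc1cc(O[Si](C(C)C)(C(C)C)C(C)C)cc(C)c1OC | intermediate
27 | (3E)-5-[2-methoxy-3-methyl-5-(triisopropylsilyloxy)phenyl]-3-methylpent-3-enal | O=CC/C(C)=C/Cc1cc(O[Si](C(C)C)(C(C)C)C(C)C)cc(C)c1OC | intermediate
28 | (2R,5R)-5-hydroxy-2-{(4E,8E)-6-hydroxy-10-[2-methoxy-3-methyl-5-(triisopropylsilyloxy)phenyl]-4,8-dimethyldeca-4,8-dien-1-yl}-2,6,6-trimethyloxan-3-one (both epimers at the side-chain carbinol) | COc1c(C)cc(O[Si](C(C)C)(C(C)C)C(C)C)cc1C/C=C(\C)CC(O)/C=C(\C)CCC[C@@]1(C)OC(C)(C)[C@H](O)CC1=O | intermediate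
29 | (2R,5R)-5-hydroxy-2-{(4E,8E)-10-[2-methoxy-3-methyl-5-(triisopropylsilyloxy)phenyl]-4,8-dimethyl-6-oxodeca-4,8-dien-1-yl}-2,6,6-trimethyloxan-3-one | COc1c(C)cc(O[Si](C(C)C)(C(C)C)C(C)C)cc1C/C=C(\C)CC(=O)/C=C(\C)CCC[C@@]1(C)OC(C)(C)[C@H](O)CC1=O | intermediate
30 | (2R,5R)-5-hydroxy-2-[(4E,8E)-10-(5-hydroxy-2-methoxy-3-methylphenyl)-4,8-dimethyl-6-oxodeca-4,8-dien-1-yl]-2,6,6-trimethyloxan-3-one (CNP0268050.2) | COc1c(C)cc(O)cc1C/C=C(\C)CC(=O)/C=C(\C)CCC[C@@]1(C)OC(C)(C)[C@H](O)CC1=O | target

## Step count and risks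

Total step count: 17.
Longest linear sequence: 11 steps (from pent-4-yn-1-ol 4 to 30 through steps 2–9 and 15–17).

The three steps most likely to fail:

Step 8 (boron aldol). The diastereoselectivity may be modest, or the sense opposite to the one assumed.

Step 9 (oxymercuration and demercuration). Borohydride may reduce the ring ketone, or the base may trigger retro-aldol cleavage. The fallback closes the ring by a radical-polar hydroalkoxylation instead; it sets out from 16 and comes back at 18. The secondary hydroxyl of 16 is silylated selectively (TBSCl, imidazole, DMF) to (3R,6R,10E)-3-(tert-butyldimethylsilyloxy)-6-hydroxy-11-iodo-2,6,10-trimethylundeca-1,10-dien-5-one F1, which removes the free allylic alcohol that would otherwise give an epoxide or a hydride shift. Cobalt-catalysed hydrogen-atom-transfer hydroalkoxylation then gives (2R,5R)-5-(tert-butyldimethylsilyloxy)-2-[(4E)-5-iodo-4-methylpent-4-en-1-yl]-2,6,6-trimethyloxan-3-one F2. Conditions: the salen complex C32H46CoN2O2 [N,N′-bis(3,5-di-tert-butylsalicylidene)ethane-1,2-diaminatocobalt, divalent cobalt] at 5 mol %, N-fluoro-2,4,6-trimethylpyridinium tetrafluoroborate, (Me2SiH)2O, PhCF3, 0 °C. HF·pyridine in THF then returns 18.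

Step 15 (fragment union). The β,γ-unsaturated aldehyde may isomerise or self-condense before it is trapped, and the trisubstituted vinyl iodide may couple slowly. The fallback forms the same bond at the ketone oxidation level by an acyl Stille coupling; it sets out from 18 and 27 and comes back at 29, so that step 16 is not needed. Stannylation of 18 ((Bu3Sn)2, Pd(PPh3)4, toluene, 80 °C) gives (2R,5R)-5-hydroxy-2,6,6-trimethyl-2-[(4E)-4-methyl-5-(tributylstannyl)pent-4-en-1-yl]oxan-3-one F3. Pinnick oxidation of 27 (NaClO2, NaH2PO4, 2-methylbut-2-ene, t-BuOH/H2O) gives (3E)-5-[2-methoxy-3-methyl-5-(triisopropylsilyloxy)phenyl]-3-methylpent-3-enoic acid F4. Under neutral conditions 1-chloro-N,N,2-trimethylprop-1-en-1-amine converts it into (3E)-5-[2-methoxy-3-methyl-5-(triisopropylsilyloxy)phenyl]-3-methylpent-3-enoyl chloride F5. Coupling of F3 and F5 (Pd(PPh3)4, THF, 50 °C) gives 29.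

Further compounds

F1 | step 9 | (3R,6R,10E)-3-(tert-butyldimethylsilyloxy)-6-hydroxy-11-iodo-2,6,10-trimethylundeca-1,10-dien-5-one | I/C=C(\C)CCC[C@@](C)(O)C(=O)C[C@@H](O[Si](C)(C)C(C)(C)C)C(C)=C
F2 | step 9 | (2R,5R)-5-(tert-butyldimethylsilyloxy)-2-[(4E)-5-iodo-4-methylpent-4-en-1-yl]-2,6,6-trimethyloxan-3-one | I/C=C(\C)CCC[C@@]1(C)OC(C)(C)[C@H](O[Si](C)(C)C(C)(C)C)CC1=O
F3 | step 15 | (2R,5R)-5-hydroxy-2,6,6-trimethyl-2-[(4E)-4-methyl-5-(tributylstannyl)pent-4-en-1-yl]oxan-3-one | CCCC[Sn](CCCC)(CCCC)/C=C(\C)CCC[C@@]1(C)OC(C)(C)[C@H](O)CC1=O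
F4 | step 15 | (3E)-5-[2-methoxy-3-methyl-5-(triisopropylsilyloxy)phenyl]-3-methylpent-3-enoic acid | OC(=O)C/C(C)=C/Cc1cc(O[Si](C(C)C)(C(C)C)C(C)C)cc(C)c1OC
F5 | step 15 | (3E)-5-[2-methoxy-3-methyl-5-(triisopropylsilyloxy)phenyl]-3-methylpent-3-enoyl chloride | ClC(=O)C/C(C)=C/Cc1cc(O[Si](C(C)C)(C(C)C)C(C)C)cc(C)c1OC
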